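**Retrosynthetic overview**

1. The strategy rests on two atoms of the dienone ring: C8'' (quaternary, bearing OMe and flavan C6) is para to the C5'' carbonyl, and the ketal carbon C8a'' is the β-carbon of the same cyclohexadienone. The dihydrofuran ring O5–C5–C6–C8''–C8a'' is therefore the only ring missing from a C6–C8'' biaryl of a flavan-4-ol and a 5''-hydroxyflav-3''-ene.
2. Last step: oxidation of the free 5''-phenol of biaryl 26 in methanol (C8''–OMe), then fluoride in the same flask (O5–C8a'', dihydrofuran closure, loss of the silyl groups).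
3. Biaryl bond C6–C8'': Negishi coupling of the 8-zincated flav-3-ene (from 22) with the 6-bromoflavan 12.
4. 12 and 22 come from the (S)-flavanones 6 and 18 (bromination/reduction/C4 inversion, and reduction/elimination respectively).
5. Both pyranone rings are made first, separately, by Mitsunobu etherification of phenols 1 and 14 with hydroxy ester 2 (sets C2 and C2'') and Friedel–Crafts acylation; then the biaryl bond; the dihydrofuran ring last.

Key step: step 19

**Remarks on the chemistry**

- Locants: flavan unit unprimed, chromene/dienone unit double-primed. TBS = tert-butyldimethylsilyl.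
- Both flavan oxygens are carried as silyl ethers. An ester at C4 would be expelled by the neighbouring O5 phenoxide (o-quinone methide formation) at the moment O5 is released in the key step.
- Assumption: rotation about the tetra-ortho-substituted C6–C8'' bond is taken to be slow at room temperature, so 25 and 26 exist as two separable atropisomers. The route uses the atropisomer of 26 in which the C5 silyloxy group and the C2'' phenyl group lie on opposite faces of the chromene plane; the other one can be returned to the mixture by thermal equilibration of the axis.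
- The 2H-chromenes 22–26 are kept at or below 70 °C and shielded from light, to avoid electrocyclic ring opening at C2''.

**Route**

Step 1
Reactants: 1 3-hydroxy-4,5-dimethoxybenzaldehyde; 2 ethyl (R)-3-hydroxy-3-phenylpropanoate
Product: 3 ethyl (S)-3-(5-formyl-2,3-dimethoxyphenoxy)-3-phenylpropanoate
Conditions: PPh3, DIAD, toluene, 0 °C to rt
Reagents that add atoms: none
Why: Mitsunobu etherification proceeds by SN2 displacement of the oxyphosphonium group, so the (R)-carbinol is inverted to the (S)-aryl ether that becomes C2 of the flavan; the formyl and ester groups are inert.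

Step 2
Reactants: 3 ethyl (S)-3-(5-formyl-2,3-dimethoxyphenoxy)-3-phenylpropanoate
Product: 5 (S)-3-(5-hydroxy-2,3-dimethoxyphenoxy)-3-phenylpropanoic acid, via aryl formate 4 (not isolated)
Conditions: mCPBA, CH2Cl2, 0 °C to rt; solvent exchange; LiOH, THF/H2O, 0 °C to rt; 1 M HCl
Reagents that add atoms: mCPBA, O=C(OO)c1cccc(Cl)c1; lithium hydroxide, [Li+].[OH-]
Why: Baeyer–Villiger oxidation of the benzaldehyde, whose ring carries a para methoxy group and therefore migrates in preference to hydride, gives the aryl formate, and hydroxide then cleaves formate and ethyl ester in one operation without touching the benzylic ether stereocentre.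

Step 3
Reactants: 5 (S)-3-(5-hydroxy-2,3-dimethoxyphenoxy)-3-phenylpropanoic acid
Product: 6 (2S)-5-hydroxy-7,8-dimethoxyflavanone
Conditions: Eaton's reagent (P2O5 in MeSO3H), rt
Reagents that add atoms: none
Why: Intramolecular Friedel–Crafts acylation can only occur at the single free position ortho to the ether oxygen, which is also activated by the ortho hydroxyl and para methoxy groups, and the base-free medium should leave the C2 stereocentre intact.

Step 4
Reactants: 6 (2S)-5-hydroxy-7,8-dimethoxyflavanone
Product: 7 (2S)-6-bromo-5-hydroxy-7,8-dimethoxyflavanone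
Conditions: NBS, MeCN, 0 °C
Reagents that add atoms: N-bromosuccinimide, O=C1CCC(=O)N1Br
Why: Electrophilic aromatic bromination takes the only unsubstituted position of the A ring (C6), which is ortho to the free phenol and to the C7 methoxy group.

Step 5
Reactants: 7 (2S)-6-bromo-5-hydroxy-7,8-dimethoxyflavanone
Product: 8 (2S)-6-bromo-5-(tert-butyldimethylsilyloxy)-7,8-dimethoxyflavanone
Conditions: TBSOTf, 2,6-lutidine, CH2Cl2, 0 °C
Reagents that add atoms: TBSOTf, CC(C)(C)[Si](C)(C)OS(=O)(=O)C(F)(F)F
Why: Silylation with the silyl triflate and a hindered pyridine base overcomes the hydrogen bond of the peri phenol without the basic conditions that would open the flavanone to the chalcone.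

Step 6
Reactants: 8 (2S)-6-bromo-5-(tert-butyldimethylsilyloxy)-7,8-dimethoxyflavanone
Product: 9 (2S,4S)-6-bromo-5-(tert-butyldimethylsilyloxy)-7,8-dimethoxyflavan-4-ol
Conditions: NaBH4, CeCl3·7H2O, MeOH/THF, −40 to 0 °C
Reagents that add atoms: none
Why: Luche reduction delivers hydride to the C4 carbonyl from the pseudo-axial direction of the half-chair with equatorial 2-phenyl and should give the 2,4-cis (4S) alcohol, while the near-neutral cerium medium suppresses ring opening at C2 and O5-to-O4 silyl transfer.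

Step 7
Reactants: 9 (2S,4S)-6-bromo-5-(tert-butyldimethylsilyloxy)-7,8-dimethoxyflavan-4-ol
Product: 10 (2S,4R)-6-bromo-5-(tert-butyldimethylsilyloxy)-7,8-dimethoxyflavan-4-yl acetate
Conditions: PPh3, DIAD, AcOH, toluene, −20 °C to rt
Reagents that add atoms: acetic acid, CC(=O)O
Why: Mitsunobu esterification inverts C4 to the 2,4-trans (4R) acetate; direct SN2 displacement and a possible ion-pair pathway both deliver acetate pseudo-axially, trans to the equatorial 2-phenyl group.

Step 8
Reactants: 10 (2S,4R)-6-bromo-5-(tert-butyldimethylsilyloxy)-7,8-dimethoxyflavan-4-yl acetate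
Product: 11 (2S,4R)-6-bromo-5-(tert-butyldimethylsilyloxy)-7,8-dimethoxyflavan-4-ol
Conditions: DIBAL-H, CH2Cl2, −78 °C; aq. Rochelle salt
Reagents that add atoms: none
Why: Reductive ester cleavage by hydride attack at the acyl carbon, at low temperature in a non-ionising solvent, frees the trans alcohol without solvolysis at the electron-rich benzylic C4 and leaves the aryl silyl ether and the aryl bromide untouched.

Step 9
Reactants: 11 (2S,4R)-6-bromo-5-(tert-butyldimethylsilyloxy)-7,8-dimethoxyflavan-4-ol
Product: 12 (2S,4R)-6-bromo-4,5-bis(tert-butyldimethylsilyloxy)-7,8-dimethoxyflavan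
Conditions: TBSOTf, 2,6-lutidine, CH2Cl2, −78 to 0 °C
Reagents that add atoms: TBSOTf, CC(C)(C)[Si](C)(C)OS(=O)(=O)C(F)(F)F
Why: Silyl triflate silylation of the hindered pseudo-axial alcohol; a silyl ether is chosen for O4 because, unlike an ester, it is not expelled when the neighbouring O5 phenoxide is released in step 19.

Step 10
Reactants: 13 3,5-dimethoxyphenol
Product: 14 2-bromo-3,5-dimethoxyphenol
Conditions: NBS, i-Pr2NH (cat.), CH2Cl2, −78 to 0 °C
Reagents that add atoms: N-bromosuccinimide, O=C1CCC(=O)N1Br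
Why: Amine-mediated electrophilic bromination of a phenol is ortho-selective (bromine is delivered from the N-bromoamine hydrogen-bonded to the phenol), the two ortho positions are equivalent, and any 4-bromo isomer is removed by chromatography.

Step 11
Reactants: 14 2-bromo-3,5-dimethoxyphenol; 2 ethyl (R)-3-hydroxy-3-phenylpropanoate
Product: 15 ethyl (S)-3-(2-bromo-3,5-dimethoxyphenoxy)-3-phenylpropanoate
Conditions: PPh3, DIAD, toluene, 0 °C to rt
Reagents that add atoms: none
Why: Mitsunobu etherification with SN2 inversion, as in step 1, sets the (S) centre that becomes C2''; the ortho-bromophenol is acidic enough to be a good pronucleophile.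

Step 12
Reactants: 15 ethyl (S)-3-(2-bromo-3,5-dimethoxyphenoxy)-3-phenylpropanoate
Product: 16 (S)-3-(2-bromo-3,5-dimethoxyphenoxy)-3-phenylpropanoic acid
Conditions: LiOH, THF/H2O, 0 °C to rt; 1 M HCl
Reagents that add atoms: lithium hydroxide, [Li+].[OH-]
Why: Saponification of the ethyl ester at low temperature is faster than β-elimination of the aryloxide, and the carboxylate formed is no longer prone to it.

Step 13
Reactants: 16 (S)-3-(2-bromo-3,5-dimethoxyphenoxy)-3-phenylpropanoic acid
Product: 18 (2S)-8-bromo-5-hydroxy-7-methoxyflavanone, via 8-bromo-5,7-dimethoxyflavanone 17 (not isolated)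
Conditions: TFAA, CH2Cl2, 0 °C to rt; evaporate; BCl3, CH2Cl2, −78 to 0 °C; aq. work-up
Reagents that add atoms: none
Why: The mixed trifluoroacetic anhydride acylates the only free position ortho to the ether oxygen (intramolecular Friedel–Crafts acylation; bromine blocks the other), and boron trichloride, chelated by the new carbonyl, then cleaves only the peri 5-methoxy group.

Step 14
Reactants: 18 (2S)-8-bromo-5-hydroxy-7-methoxyflavanone
Product: 19 (2S)-8-bromo-5-(tert-butyldimethylsilyloxy)-7-methoxyflavanone
Conditions: TBSOTf, 2,6-lutidine, CH2Cl2, 0 °C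
Reagents that add atoms: TBSOTf, CC(C)(C)[Si](C)(C)OS(=O)(=O)C(F)(F)F
Why: Silyl triflate silylation of the chelated phenol under non-basic conditions, as in step 5, protects O5'' for the organometallic step without risk to C2''.

Step 15
Reactants: 19 (2S)-8-bromo-5-(tert-butyldimethylsilyloxy)-7-methoxyflavanone
Product: 20 (2S,4S)-8-bromo-5-(tert-butyldimethylsilyloxy)-7-methoxyflavan-4-ol
Conditions: NaBH4, CeCl3·7H2O, MeOH/THF, −40 to 0 °C
Reagents that add atoms: none
Why: Luche reduction as in step 6 should give the 2,4-cis alcohol; the configuration at C4 is of no consequence because this centre is removed in step 16.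

Step 16
Reactants: 20 (2S,4S)-8-bromo-5-(tert-butyldimethylsilyloxy)-7-methoxyflavan-4-ol
Product: 22 (2S)-8-bromo-5-(tert-butyldimethylsilyloxy)-7-methoxyflav-3-ene, via benzylic mesylate 21 (not isolated)
Conditions: MsCl, Et3N, CH2Cl2, 0 °C to rt
Reagents that add atoms: none
Why: The electron-rich benzylic mesylate ionises and loses H-3 under amine base (E1-type β-elimination), which gives the 2H-chromene under non-acidic conditions that avoid Friedel–Crafts self-condensation.

Step 17
Reactants: 22 (2S)-8-bromo-5-(tert-butyldimethylsilyloxy)-7-methoxyflav-3-ene; 12 (2S,4R)-6-bromo-4,5-bis(tert-butyldimethylsilyloxy)-7,8-dimethoxyflavan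
Product: 25 (2S,4R)-4,5-bis(tert-butyldimethylsilyloxy)-6-[(2S)-5-(tert-butyldimethylsilyloxy)-7-methoxyflav-3-en-8-yl]-7,8-dimethoxyflavan (both atropisomers), via aryllithium 23 (not isolated), via arylzinc chloride 24 (not isolated)
Conditions: 22, t-BuLi (2 equiv), THF, −78 °C; ZnCl2, −78 °C to rt; then 12, Pd2(dba)3, RuPhos, THF/NMP, 70 °C
Reagents that add atoms: none
Why: Bromine–lithium exchange at −78 °C is faster than any deprotonation and the silyl ether para to lithium cannot migrate, transmetalation gives an arylzinc flanked by two ortho oxygens, and Negishi coupling with a bulky dialkylbiarylphosphine–palladium catalyst is a base-free method for tetra-ortho-substituted biaryls that leaves the silyl ethers and the chromene intact.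

Step 18
Reactants: 25 (2S,4R)-4,5-bis(tert-butyldimethylsilyloxy)-6-[(2S)-5-(tert-butyldimethylsilyloxy)-7-methoxyflav-3-en-8-yl]-7,8-dimethoxyflavan
Product: 26 (2S,4R)-4,5-bis(tert-butyldimethylsilyloxy)-6-[(2S)-5-hydroxy-7-methoxyflav-3-en-8-yl]-7,8-dimethoxyflavan (single atropisomer)
Conditions: K2CO3, MeOH/THF, 0 °C to rt; chromatographic separation of the atropisomers
Reagents that add atoms: none
Why: Base-mediated methanolysis of aryl silyl ethers is strongly retarded by ortho substitution, so only the 5''-silyl ether, which has a free ortho position, should be cleaved while the C5 silyl ether (flanked by the biaryl bond and the peri C4 substituent) and the alkyl silyl ether survive.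

Step 19
Reactants: 26 (2S,4R)-4,5-bis(tert-butyldimethylsilyloxy)-6-[(2S)-5-hydroxy-7-methoxyflav-3-en-8-yl]-7,8-dimethoxyflavan
Product: 29 6''-demethoxyneocalycopterone, via quinol ether dienone 27 (not isolated), via C4 silyl ether 28 (not isolated)
Conditions: PhI(OAc)2, MeOH, −20 to 0 °C; evaporate; TBAF, THF, 0 °C to rt
Reagents that add atoms: methanol, CO
Why: Ligand exchange of the free 5''-phenol on iodine(III) and loss of iodobenzene give a phenoxonium ion that methanol captures at the para carbon C8'' (the known para-quinol ether formation from 4-arylphenols) to give dienone 27, while the electron-rich flavan ring is inert because both of its oxygens are silylated. Fluoride then cleaves the aryl silyl ether first, and the O5 phenoxide adds to C8a'', the β-carbon of the C5''=O/C4a''=C8a'' enone, in a 5-exo-trig oxa-Michael reaction that closes the dihydrofuran ring (O5–C5–C6–C8''–C8a''); the extended dienolate is protonated at C3'', so the alkene settles in conjugation at C4''=C4a'', and the slower cleavage of the C4 silyl ether ends the sequence. C8'' is controlled by the biaryl axis: in the atropisomer used, the bulky C5 silyloxy group covers the chromene face anti to the C2'' phenyl group, so methanol should enter from the face flanked by the C7 methoxy group and the flavan ring is pushed to the anti face. C8a'' follows from C8'', because the five-membered ring can only be cis-fused, which places O5 axial (anomeric) and trans to the equatorial C2'' phenyl group as in the target. The step needs para attack at C8'' rather than at C6'' or the vinylogous C3'', for which the larger para coefficient of the phenoxonium ion is relied on, and closure at C8a'' rather than C7'', which is favoured because only attack at C8a'' gives a dienolate extended through C4''=C3'' and a product that keeps the C6''=C7'' vinylogous ester. No ester is present at C4, so the freed phenoxide has no leaving group to expel.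

**Compound list**

1 | 3-hydroxy-4,5-dimethoxybenzaldehyde | COc1cc(C=O)cc(O)c1OC | starting material
2 | ethyl (R)-3-hydroxy-3-phenylpropanoate | CCOC(=O)C[C@@H](O)c1ccccc1 | starting material
3 | ethyl (S)-3-(5-formyl-2,3-dimethoxyphenoxy)-3-phenylpropanoate | CCOC(=O)C[C@H](Oc1cc(C=O)cc(OC)c1OC)c1ccccc1 | intermediate
4 | ethyl (S)-3-(5-formyloxy-2,3-dimethoxyphenoxy)-3-phenylpropanoate | CCOC(=O)C[C@H](Oc1cc(OC=O)cc(OC)c1OC)c1ccccc1 | intermediate
5 | (S)-3-(5-hydroxy-2,3-dimethoxyphenoxy)-3-phenylpropanoic acid | OC(=O)C[C@H](Oc1cc(O)cc(OC)c1OC)c1ccccc1 | intermediate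
6 | (2S)-5-hydroxy-7,8-dimethoxyflavanone | O=C1C[C@@H](c2ccccc2)Oc2c(OC)c(OC)cc(O)c12 | intermediate
7 | (2S)-6-bromo-5-hydroxy-7,8-dimethoxyflavanone | O=C1C[C@@H](c2ccccc2)Oc2c(OC)c(OC)c(Br)c(O)c12 | intermediate
8 | (2S)-6-bromo-5-(tert-butyldimethylsilyloxy)-7,8-dimethoxyflavanone | O=C1C[C@@H](c2ccccc2)Oc2c(OC)c(OC)c(Br)c(O[Si](C)(C)C(C)(C)C)c12 | intermediate
9 | (2S,4S)-6-bromo-5-(tert-butyldimethylsilyloxy)-7,8-dimethoxyflavan-4-ol (2,4-cis) | O[C@H]1C[C@@H](c2ccccc2)Oc2c(OC)c(OC)c(Br)c(O[Si](C)(C)C(C)(C)C)c12 | intermediate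
10 | (2S,4R)-6-bromo-5-(tert-butyldimethylsilyloxy)-7,8-dimethoxyflavan-4-yl acetate (2,4-trans) | CC(=O)O[C@@H]1C[C@@H](c2ccccc2)Oc2c(OC)c(OC)c(Br)c(O[Si](C)(C)C(C)(C)C)c12 | intermediate
11 | (2S,4R)-6-bromo-5-(tert-butyldimethylsilyloxy)-7,8-dimethoxyflavan-4-ol | O[C@@H]1C[C@@H](c2ccccc2)Oc2c(OC)c(OC)c(Br)c(O[Si](C)(C)C(C)(C)C)c12 | intermediate
12 | (2S,4R)-6-bromo-4,5-bis(tert-butyldimethylsilyloxy)-7,8-dimethoxyflavan | CC(C)(C)[Si](C)(C)O[C@@H]1C[C@@H](c2ccccc2)Oc2c(OC)c(OC)c(Br)c(O[Si](C)(C)C(C)(C)C)c12 | intermediate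
13 | 3,5-dimethoxyphenol | COc1cc(O)cc(OC)c1 | starting material
14 | 2-bromo-3,5-dimethoxyphenol | COc1cc(O)c(Br)c(OC)c1 | intermediate
15 | ethyl (S)-3-(2-bromo-3,5-dimethoxyphenoxy)-3-phenylpropanoate | CCOC(=O)C[C@H](Oc1cc(OC)cc(OC)c1Br)c1ccccc1 | intermediate
16 | (S)-3-(2-bromo-3,5-dimethoxyphenoxy)-3-phenylpropanoic acid | OC(=O)C[C@H](Oc1cc(OC)cc(OC)c1Br)c1ccccc1 | intermediate
17 | (2S)-8-bromo-5,7-dimethoxyflavanone | O=C1C[C@@H](c2ccccc2)Oc2c(Br)c(OC)cc(OC)c12 | intermediate
18 | (2S)-8-bromo-5-hydroxy-7-methoxyflavanone | O=C1C[C@@H](c2ccccc2)Oc2c(Br)c(OC)cc(O)c12 | intermediate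
19 | (2S)-8-bromo-5-(tert-butyldimethylsilyloxy)-7-methoxyflavanone | O=C1C[C@@H](c2ccccc2)Oc2c(Br)c(OC)cc(O[Si](C)(C)C(C)(C)C)c12 | intermediate
20 | (2S,4S)-8-bromo-5-(tert-butyldimethylsilyloxy)-7-methoxyflavan-4-ol | O[C@H]1C[C@@H](c2ccccc2)Oc2c(Br)c(OC)cc(O[Si](C)(C)C(C)(C)C)c12 | intermediate
21 | (2S,4S)-8-bromo-5-(tert-butyldimethylsilyloxy)-7-methoxyflavan-4-yl methanesulfonate | CS(=O)(=O)O[C@H]1C[C@@H](c2ccccc2)Oc2c(Br)c(OC)cc(O[Si](C)(C)C(C)(C)C)c12 | intermediate
22 | (2S)-8-bromo-5-(tert-butyldimethylsilyloxy)-7-methoxyflav-3-ene | CC(C)(C)[Si](C)(C)Oc1cc(OC)c(Br)c2O[C@H](c3ccccc3)C=Cc12 | intermediate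
23 | (2S)-5-(tert-butyldimethylsilyloxy)-8-lithio-7-methoxyflav-3-ene | CC(C)(C)[Si](C)(C)Oc1cc(OC)c([Li])c2O[C@H](c3ccccc3)C=Cc12 | intermediate
24 | [(2S)-5-(tert-butyldimethylsilyloxy)-7-methoxyflav-3-en-8-yl]zinc chloride | CC(C)(C)[Si](C)(C)Oc1cc(OC)c([Zn]Cl)c2O[C@H](c3ccccc3)C=Cc12 | intermediate
25 | (2S,4R)-4,5-bis(tert-butyldimethylsilyloxy)-6-[(2S)-5-(tert-butyldimethylsilyloxy)-7-methoxyflav-3-en-8-yl]-7,8-dimethoxyflavan, both atropisomers about C6–C8'' | COc1cc(O[Si](C)(C)C(C)(C)C)c2C=C[C@@H](c3ccccc3)Oc2c1-c1c(O[Si](C)(C)C(C)(C)C)c2c(c(OC)c1OC)O[C@H](c1ccccc1)C[C@H]2O[Si](C)(C)C(C)(C)C | intermediate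
26 | (2S,4R)-4,5-bis(tert-butyldimethylsilyloxy)-6-[(2S)-5-hydroxy-7-methoxyflav-3-en-8-yl]-7,8-dimethoxyflavan, atropisomer with the C5–OSi and C2''–Ph bonds on opposite faces of the chromene plane | COc1cc(O)c2C=C[C@@H](c3ccccc3)Oc2c1-c1c(O[Si](C)(C)C(C)(C)C)c2c(c(OC)c1OC)O[C@H](c1ccccc1)C[C@H]2O[Si](C)(C)C(C)(C)C | intermediate
27 | (2S,4R)-4,5-bis(tert-butyldimethylsilyloxy)-6-[(2S)-7,8-dimethoxy-5-oxo-2-phenyl-5,8-dihydro-2H-chromen-8-yl]-7,8-dimethoxyflavan, C8'' configured as in 29 | COC1=CC(=O)C2=C(O[C@H](c3ccccc3)C=C2)[C@]1(OC)c1c(O[Si](C)(C)C(C)(C)C)c2c(c(OC)c1OC)O[C@H](c1ccccc1)C[C@H]2O[Si](C)(C)C(C)(C)C | intermediate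
28 | 4-O-(tert-butyldimethylsilyl)-6''-demethoxyneocalycopterone | COC1=CC(=O)C2=CC[C@@H](c3ccccc3)O[C@]23Oc2c4c(c(OC)c(OC)c2[C@]13OC)O[C@H](c1ccccc1)C[C@H]4O[Si](C)(C)C(C)(C)C | intermediate
29 | 6''-demethoxyneocalycopterone, (2S,4R,2''S,8''S,8a''S) | COC1=CC(=O)C2=CC[C@@H](c3ccccc3)O[C@]23Oc2c4c(c(OC)c(OC)c2[C@]13OC)O[C@H](c1ccccc1)C[C@H]4O | target

**Step count**

Total: 19 steps. Longest linear sequence: 12 steps (steps 1–9, then 17–19).

**Steps most likely to fail**

1. Step 19 (key step). Methanol may be captured at C3'' (the phenoxonium ion is delocalised through C4a'' into the C3''=C4'' bond) or at the unhindered C6'' instead of the congested C8'', and shielding of one face of C8'' by the axis may be incomplete. The fallback sets out from 20 and returns at 29; it carries the future alkene as a 4''-methoxy group. Acid-catalysed methanolysis of 20 (PPTS, MeOH; SN1 with pseudo-axial capture) gives (2S,4R)-8-bromo-5-(tert-butyldimethylsilyloxy)-4,7-dimethoxyflavan F1, which has no C3=C4 bond. Coupling of F1 with 12 under the conditions of step 17 gives the 4''-methoxy tris(silyl ether) biaryl F2, and K2CO3 in MeOH as in step 18 gives the 5''-phenol F3. PhI(OAc)2 in MeOH can then lead only to the para-quinol ether dienone F4, which is isolated so that its C8'' epimers can be separated before ring closure. TBAF followed by DBU then brings about oxa-Michael closure at C8a'' and E1cB loss of methanol from C4'' (β to the C5'' enolate), which installs C4''=C4a'' and gives 29.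

2. Step 17. Oxidative addition into the electron-rich, doubly ortho-substituted bromide 12 and transmetalation of the equally hindered arylzinc may be so slow that the arylzinc is consumed by protonation or homocoupling. The fallback sets out from 22 and returns at 25. Bromine–lithium exchange of 22 (t-BuLi, −78 °C) and quench with 2-isopropoxy-4,4,5,5-tetramethyl-1,3,2-dioxaborolane give the isolable pinacol boronate (2S)-5-(tert-butyldimethylsilyloxy)-7-methoxy-8-(4,4,5,5-tetramethyl-1,3,2-dioxaborolan-2-yl)flav-3-ene F5. Suzuki–Miyaura coupling of F5 with 12 (palladium precatalyst of a biarylphosphine made for tetra-ortho-substituted biaryls, K3PO4, toluene/water, 80 °C) gives 25.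

3. Step 7. The oxyphosphonium intermediate may ionise at the electron-rich benzylic carbon and lose H-3 (elimination to the flav-3-ene), or inversion may be incomplete. The fallback sets out from 9 and returns at 10: acid-catalysed acetolysis (AcOH, cat. camphorsulfonic acid, CH2Cl2, 0 °C) under equilibrating conditions. The C4 cation is captured pseudo-axially and any flav-3-ene is reprotonated to the same cation, so the thermodynamically preferred trans acetate 10 should accumulate; no new compound is made.

**Further compounds**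

F1 | step 19 | (2S,4R)-8-bromo-5-(tert-butyldimethylsilyloxy)-4,7-dimethoxyflavan | CO[C@@H]1C[C@@H](c2ccccc2)Oc2c(Br)c(OC)cc(O[Si](C)(C)C(C)(C)C)c12
F2 | step 19 | (2S,4R)-4,5-bis(tert-butyldimethylsilyloxy)-6-[(2S,4R)-5-(tert-butyldimethylsilyloxy)-4,7-dimethoxyflavan-8-yl]-7,8-dimethoxyflavan | COc1cc(O[Si](C)(C)C(C)(C)C)c2[C@H](OC)C[C@@H](c3ccccc3)Oc2c1-c1c(O[Si](C)(C)C(C)(C)C)c2c(c(OC)c1OC)O[C@H](c1ccccc1)C[C@H]2O[Si](C)(C)C(C)(C)C
F3 | step 19 | (2S,4R)-4,5-bis(tert-butyldimethylsilyloxy)-6-[(2S,4R)-5-hydroxy-4,7-dimethoxyflavan-8-yl]-7,8-dimethoxyflavan | COc1cc(O)c2[C@H](OC)C[C@@H](c3ccccc3)Oc2c1-c1c(O[Si](C)(C)C(C)(C)C)c2c(c(OC)c1OC)O[C@H](c1ccccc1)C[C@H]2O[Si](C)(C)C(C)(C)C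
F4 | step 19 | (2S,4R)-4,5-bis(tert-butyldimethylsilyloxy)-6-[(2S,4R)-4,7,8-trimethoxy-5-oxo-2-phenyl-3,4,5,8-tetrahydro-2H-chromen-8-yl]-7,8-dimethoxyflavan, C8'' configured as in 29 | COC1=CC(=O)C2=C(O[C@H](c3ccccc3)C[C@H]2OC)[C@]1(OC)c1c(O[Si](C)(C)C(C)(C)C)c2c(c(OC)c1OC)O[C@H](c1ccccc1)C[C@H]2O[Si](C)(C)C(C)(C)C
F5 | step 17 | (2S)-5-(tert-butyldimethylsilyloxy)-7-methoxy-8-(4,4,5,5-tetramethyl-1,3,2-dioxaborolan-2-yl)flav-3-ene | CC(C)(C)[Si](C)(C)Oc1cc(OC)c(B2OC(C)(C)C(C)(C)O2)c2O[C@H](c3ccccc3)C=Cc12
F0 | step 7 | none | none
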